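| flask | E | L | remark | time |
|---|---|---|---|---|
| grey | 10 mM | 2.9 mM | run made earlier |  |
| teal | 10 mM | 7.2 mM | run made earlier |  |
| amber | 23 mM | 11 mM | run made earlier |  |
| autumn | 30 mM | 4.00 mM |  | 4.0 min |
| dusk | 15 mM | 8.00 mM |  | 4.0 min |
| spring | 30 mM | 11.0 mM |  | 4.0 min |
| noon | 10 mM | 11.0 mM |  | 4.0 min |

- grey (time / min: Z / %, E / %): 0.833: 10.9, 87.1; 1.50: 11.9, 82.7; 2.50: 12.8, 78.1; 3.00: 12.5, 77.1; 4.00: 11.8, 74.1
- teal (time / min: Z / %, E / %): 0.333: 11.7, 87.9; 1.00: 22.4, 67.7; 2.00: 26.4, 58.5; 3.00: 26.4, 48.3; 4.00: 27.7, 42.1
- amber (time / min: Z / %, E / %): 0.333: 13.7, 80.5; 1.00: 24.9, 66.6; 2.00: 23.9, 58.6; 3.00: 22.5, 54.8; 4.00: 21.5, 54.1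

(standard deviation of a reading: 1 percentage point)

- the earlier runs were read with a standard deviation of 1 percentage point

- all flasks from highest to lowest amount of Z, in percent of the E charged, at 4.0 min (autumn / dusk / spring / noon)
- the same order at 12 s (autumn / dusk / spring / noon)
- the amount of Z, in percent of the E charged of the flask you put first, at 4.0 min
- the amount of Z, in percent of the E charged of the flask you put last, at 4.0 min

One tally stands out in the grey and amber runs: the E lost comes up near the L charged, which reads as one L taken for each E lost. At the last amber reading E has fallen by 10.6 mM against 11 mM of L charged, and at the last grey reading by 2.59 mM against 2.9 mM. Z does not close the tally, since Z and E together read 75.6% at that amber reading, so the E lost stands partly as something unread. The natural zero is an even split between Z and that partner. Against it stands the Z share, the Z present over the E lost, averaged over the last readings of the runs: 0.467, close to half.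

This gives a bench rule. With L as limiting reagent, and with the L charged reacted by the reading, Z in percent of the E charged is the Z share times [L]/[E] as charged. Autumn gets 6.23%, spring 17.1% and dusk 24.9%. The border is that ratio itself: noon has 1.10, so its 51.4% is void and time must enter. The last teal reading, taken as second order, gives k = 0.0683 mM⁻¹ min⁻¹. Integrated with the Z share, this gives noon 36.3% and lowers dusk to 23.1%, so noon stands first. At 12 s the fraction of E lost starts as k[L]t: 5.47% for autumn, 10.9% for dusk, and 15.0% for spring and noon. Z at that early time is read as following the E lost, as at the first teal reading, with Z at 11.7% of 12.1% E lost. [L] falls proportionally faster in spring than in noon, as spring's [E] is higher, so this reckoning puts noon first at 12 s, then spring, dusk and autumn.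

The forecast, holding that “each E consumes one L”, gives noon > dusk > spring > autumn at 4.0 min, noon > spring > dusk > autumn at 12 s, 6.2% for autumn, and 38% for noon, above the reckoning here.

The flasks give noon > dusk > spring > autumn at 4.0 min, with noon at 36.0% and autumn at 5.95%, and noon > spring > dusk > autumn at 12 s.

    E + L → Z + J (k = 1.09 L mol⁻¹ s⁻¹)
    L + Z → X + J (k = 0.0563 L mol⁻¹ s⁻¹)
    L + X → Q + J (k = 0.223 L mol⁻¹ s⁻¹)
    L + Q → G + J (k = 1.10 L mol⁻¹ s⁻¹)
    Z ⇌ D (K = 1.31, k = 0.0104 s⁻¹)

In autumn the half-life of Z by the forward step to D alone is 1.1 min, short against 4.0 min. By then Z is made at 0.0870 of the rate at which it is used up, each step taken net, and D stands at 7.29% beside Z at 5.95%. A further flask like autumn, charged with 2.4 mM of L, gets 3.74% from the Z share times its ratio. Computed, it holds 3.58% at 4.0 min.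

The earlier runs and the new flask were computed from invented constants, noise included.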